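## Retrosynthetic overview

1. The last bond made between the two halves is the depside ester, from the ring A carbonyl to O-4 of ring B. The ring B carboxyl stays masked as a benzyl ester until a closing hydrogenolysis.
2. The plan rests on ring B. C1 (carboxyl) is flanked by C2 (heptyl) and C6 (methoxy), and the oxygen on C4, para to C1, must be a free phenol for acylation while the oxygen on C6 is already a methyl ether.
3. Ring B is therefore built rather than bought. C2–C3 and C1–C6 come from a [4+2] union of benzyl dec-2-ynoate (C1, C2, ester, heptyl) with 1,1-dimethoxy-3-(trimethylsilyloxy)buta-1,3-diene (C3–C6). The acetal end becomes C6-OMe and the silyl enol ether end becomes C4-OH.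
4. Ring A is a purchased arene. 1-Chloro-3,5-dimethoxybenzene takes up heptyl and CO2 on adjacent carbons through an aryne, and BCl3 then frees the hydroxyl next to the carboxyl.
5. Ring order: ring B is the only ring constructed (step 4), and ring A is carried in intact and joined in step 8.

Key step: step 4

Remark: the target has no stereocentre and no configured double bond, so no step sets or protects configuration. Heptyllithium is not assumed to be purchasable and is made in a step of its own.

## Route

Step 1
Reactants: 1 non-1-yne; 2 benzyl chloroformate
Product: 4 benzyl dec-2-ynoate, via non-1-ynyllithium 3 (not isolated)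
Conditions: n-BuLi (1.05 equiv), THF, −78 °C, 30 min; cannulate into 2 (1.3 equiv), THF, −78 °C to 0 °C
Reagents that add atoms: none
Why: Deprotonation of a terminal alkyne and C-acylation of the lithium acetylide with a chloroformate is the standard alkoxycarbonylation route to 2-alkynoates, and adding the acetylide to excess chloroformate in the cold should keep a second addition to the product ester from competing.

Step 2
Reactants: 5 1,1-dimethoxyethene; 6 acetyl chloride
Product: 7 4,4-dimethoxybut-3-en-2-one
Conditions: 6 (1 equiv) added dropwise to 5 (2.2 equiv), Et2O, 0 °C to reflux, 3 h; distillation under reduced pressure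
Reagents that add atoms: none
Why: This is the C-acylation of a ketene acetal by an acid chloride, in which the electron-rich CH2 of 5 attacks 6 and the second equivalent of 5 takes up the HCl (ending as methyl acetate and chloromethane), which should favour proton loss to the push–pull enone over chloride demethylation.

Step 3
Reactants: 7 4,4-dimethoxybut-3-en-2-one
Product: 8 1,1-dimethoxy-3-(trimethylsilyloxy)buta-1,3-diene
Conditions: TMSCl (1.5 equiv), Et3N (2 equiv), ZnCl2 (3 mol%), toluene, 40 °C, 16 h; filter under Ar, distil under reduced pressure
Reagents that add atoms: chlorotrimethylsilane (TMSCl), C[Si](C)(C)Cl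
Why: Soft enolisation and O-silylation of a methyl ketone is the usual preparation of 2-silyloxybutadienes, and only the CH3 side of 7 carries enolisable hydrogens, so one enol silane alone is possible.

Step 4
Reactants: 4 benzyl dec-2-ynoate; 8 1,1-dimethoxy-3-(trimethylsilyloxy)buta-1,3-diene
Product: 11 benzyl 2-heptyl-4-hydroxy-6-methoxybenzoate, via cyclohexa-1,4-diene cycloadduct 9 (not isolated), via aryl trimethylsilyl ether 10 (not isolated)
Conditions: 8 (3 equiv, in portions), neat or minimal xylene, sealed tube, Ar, 140–150 °C, 24–48 h; then 1 M aq HCl, THF, rt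
Reagents that add atoms: none
Why: The diene 8 carries three oxygen donors that all push electron density to its terminal CH2, so this carbon attacks the heptyl-bearing β-carbon of ynoate 4 while the acetal carbon bonds to the α-carbon, either in one asynchronous normal-electron-demand Diels–Alder event or as a Michael addition followed by collapse of the allenolate on the dimethoxycarbenium end, both leading to cyclohexa-1,4-diene 9. The closest known reaction type is the Diels–Alder benzannulation of 1,1-dialkoxy-3-silyloxybuta-1,3-dienes with acetylenic esters to 4-hydroxy-6-alkoxybenzoates, which is documented for β-alkyl 2-alkynoates as well, although these need prolonged heating and excess diene. Ring B, the only ring closed, forms as a six-membered carbocycle by intermolecular [4+2] cycloaddition that makes C2–C3 and C1–C6. Aromatisation follows by 1,4-elimination of methanol from 9 (H from C3, one methoxy from C6) to give 10, and the acidic work-up cleaves the aryl silyl ether to phenol 11. No stereocentre is created, so the only selectivity required is regiochemical, and it is secured by the matched polarisation of the two partners. The same event differentiates the oxygens, because the acetal carbon can keep only one methoxy (C6-OMe) and the silyl enol ether carbon can only end as the free C4-OH, with the benzyl ester already in place at C1.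

Step 5
Reactants: 12 1-bromoheptane
Product: 13 heptyllithium (ether solution, titrated and used at once)
Conditions: Li wire (2.3 equiv), Et2O, −10 °C, Ar
Reagents that add atoms: lithium metal, [Li]
Why: Reductive lithiation of a primary alkyl bromide with lithium metal in ether is the classical preparation of n-alkyllithiums, and the low temperature holds back Wurtz coupling.

Step 6
Reactants: 14 1-chloro-3,5-dimethoxybenzene; 13 heptyllithium
Product: 18 2-heptyl-4,6-dimethoxybenzoic acid, via 2-chloro-4,6-dimethoxyphenyllithium 15 (not isolated), via 3,5-dimethoxybenzyne 16 (not isolated), via 2-heptyl-4,6-dimethoxyphenyllithium 17 (not isolated)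
Conditions: 13 (3 equiv), Et2O, −20 °C to rt, 4 h; then excess dry CO2, −78 °C to rt; 2 M aq HCl
Reagents that add atoms: carbon dioxide, O=C=O
Why: In this aryne alkylation–carboxylation one equivalent of 13 removes the hydrogen between Cl and OMe, loss of LiCl gives aryne 16, a second equivalent adds at the aryne carbon remote from the adjacent methoxy so that the charge of 17 sits beside that inductively stabilising oxygen, and CO2 traps this carbanion, which places heptyl and carboxyl on neighbouring carbons.

Step 7
Reactants: 18 2-heptyl-4,6-dimethoxybenzoic acid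
Product: 20 2-heptyl-6-hydroxy-4-methoxybenzoic acid, via cyclic chloroborate 19 (not isolated)
Conditions: BCl3 (1 M in CH2Cl2, 2.5 equiv), CH2Cl2, −10 °C to rt, 2 h; ice-water
Reagents that add atoms: none
Why: In this chelation-directed ether cleavage BCl3 binds the carboxyl group and reaches only the neighbouring C6 methoxy through a six-membered chelate, so that methyl leaves as chloromethane while the para methoxy, which lacks this assistance, should survive at or below room temperature.

Step 8
Reactants: 20 2-heptyl-6-hydroxy-4-methoxybenzoic acid; 11 benzyl 2-heptyl-4-hydroxy-6-methoxybenzoate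
Product: 22 benzyl 2-heptyl-4-[(2-heptyl-6-hydroxy-4-methoxybenzoyl)oxy]-6-methoxybenzoate, via mixed trifluoroacetic anhydride 21 (not isolated)
Conditions: TFAA (4 equiv), toluene, 0 °C to rt, 4 h; evaporate; aq NaHCO3 wash
Reagents that add atoms: none
Why: Mixed-anhydride esterification with TFAA is the standard depside coupling, since the electron-rich doubly ortho-substituted acyl group of 21 ionises readily towards an acylium-like species that the unhindered 4-OH of 11 captures, whereas the 6-OH of 20 is tied up in a hydrogen bond to its own carbonyl and any aryl trifluoroacetate is cleaved by the bicarbonate wash.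

Step 9
Reactants: 22 benzyl 2-heptyl-4-[(2-heptyl-6-hydroxy-4-methoxybenzoyl)oxy]-6-methoxybenzoate
Product: 23 2-heptyl-4-[(2-heptyl-6-hydroxy-4-methoxybenzoyl)oxy]-6-methoxybenzoic acid (target)
Conditions: H2 (1 atm), 10% Pd/C, EtOAc, rt
Reagents that add atoms: none
Why: Catalytic hydrogenolysis cleaves only the benzylic C–O bond of the benzyl ester, and the aryl ester link of the depside, the methyl ethers and the phenol are inert to H2 over Pd/C.

## Compound list

1 | non-1-yne | C#CCCCCCCC | starting material
2 | benzyl chloroformate | O=C(Cl)OCc1ccccc1 | starting material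
3 | non-1-ynyllithium | [Li]C#CCCCCCCC | intermediate
4 | benzyl dec-2-ynoate | CCCCCCCC#CC(=O)OCc1ccccc1 | intermediate
5 | 1,1-dimethoxyethene | C=C(OC)OC | starting material
6 | acetyl chloride | CC(=O)Cl | starting material
7 | 4,4-dimethoxybut-3-en-2-one | CC(=O)C=C(OC)OC | intermediate
8 | 1,1-dimethoxy-3-(trimethylsilyloxy)buta-1,3-diene | C=C(O[Si](C)(C)C)C=C(OC)OC | intermediate
9 | benzyl 2-heptyl-6,6-dimethoxy-4-(trimethylsilyloxy)cyclohexa-1,4-diene-1-carboxylate | CCCCCCCC1=C(C(=O)OCc2ccccc2)C(OC)(OC)C=C(O[Si](C)(C)C)C1 | intermediate
10 | benzyl 2-heptyl-6-methoxy-4-(trimethylsilyloxy)benzoate | CCCCCCCc1cc(O[Si](C)(C)C)cc(OC)c1C(=O)OCc1ccccc1 | intermediate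
11 | benzyl 2-heptyl-4-hydroxy-6-methoxybenzoate | CCCCCCCc1cc(O)cc(OC)c1C(=O)OCc1ccccc1 | intermediate
12 | 1-bromoheptane | CCCCCCCBr | starting material
13 | heptyllithium | [Li]CCCCCCC | intermediate
14 | 1-chloro-3,5-dimethoxybenzene | COc1cc(Cl)cc(OC)c1 | starting material
15 | 2-chloro-4,6-dimethoxyphenyllithium | [Li]c1c(Cl)cc(OC)cc1OC | intermediate
16 | 3,5-dimethoxybenzyne (1,2-didehydro-3,5-dimethoxybenzene) | COC1=CC(OC)=CC#C1 | intermediate
17 | 2-heptyl-4,6-dimethoxyphenyllithium | [Li]c1c(CCCCCCC)cc(OC)cc1OC | intermediate
18 | 2-heptyl-4,6-dimethoxybenzoic acid | CCCCCCCc1cc(OC)cc(OC)c1C(=O)O | intermediate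
19 | 2-chloro-5-heptyl-7-methoxy-4H-1,3,2-benzodioxaborinin-4-one | CCCCCCCc1cc(OC)cc2OB(Cl)OC(=O)c12 | intermediate
20 | 2-heptyl-6-hydroxy-4-methoxybenzoic acid | CCCCCCCc1cc(OC)cc(O)c1C(=O)O | intermediate
21 | 2-heptyl-6-hydroxy-4-methoxybenzoic trifluoroacetic anhydride | CCCCCCCc1cc(OC)cc(O)c1C(=O)OC(=O)C(F)(F)F | intermediate
22 | benzyl 2-heptyl-4-[(2-heptyl-6-hydroxy-4-methoxybenzoyl)oxy]-6-methoxybenzoate | CCCCCCCc1cc(OC)cc(O)c1C(=O)Oc1cc(CCCCCCC)c(C(=O)OCc2ccccc2)c(OC)c1 | intermediate
23 | 2-heptyl-4-[(2-heptyl-6-hydroxy-4-methoxybenzoyl)oxy]-6-methoxybenzoic acid | CCCCCCCc1cc(OC)cc(O)c1C(=O)Oc1cc(CCCCCCC)c(C(=O)O)c(OC)c1 | target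

## Step count and risks

Total step count: 9.

Longest linear sequence: 5 steps (5 → 7 → 8 → 11 → 22 → 23). The ring A arm 12 → 13 → 18 → 20 → 22 → 23 is equally long.

**Steps most likely to fail**

**1. Step 4 (key step).**
- What may go wrong: the β-heptyl group lowers the dienophilicity of the alkyne. At the temperature needed, the diene may be used up by thermal decomposition, silyl migration or adventitious hydrolysis before it adds, so conversion may stall.
- Fallback: it sets out from 18 and comes back at 11. It gives up ring construction and tells the two oxygens apart on the ready-made arene by protecting-group logic.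
- BBr3 (CH2Cl2, −78 °C to rt) strips both methyl ethers to give 2-heptyl-4,6-dihydroxybenzoic acid F1.
- BnBr with KHCO3 in DMF alkylates only the carboxylate to give benzyl 2-heptyl-4,6-dihydroxybenzoate F2.
- One equivalent of allyl bromide with K2CO3 in acetone takes the non-chelated 4-OH and gives benzyl 4-(allyloxy)-2-heptyl-6-hydroxybenzoate F3.
- MeI with K2CO3 in warm DMF methylates the remaining hydrogen-bonded 6-OH to give benzyl 4-(allyloxy)-2-heptyl-6-methoxybenzoate F4.
- Pd(PPh3)4 with morpholine in THF removes the allyl group and delivers 11.

**2. Step 6.**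
- What may go wrong: lithiation may occur between the two methoxy groups, which cannot lead to an aryne. The product aryllithium may add to a further aryne. Organolithium may add twice to the lithium carboxylate during the CO2 quench.
- Fallback: it sets out from 14, with 12 as the heptyl source, and comes back at 18. It installs the two substituents one after the other without an aryne.
- 12 and Mg in THF give heptylmagnesium bromide F5.
- Kumada coupling of F5 with 14 under NiCl2(dppp) (dppp = 1,3-bis(diphenylphosphino)propane) in refluxing Et2O/THF gives 1-heptyl-3,5-dimethoxybenzene F6.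
- Vilsmeier–Haack formylation (POCl3, DMF) at the position ortho to heptyl and ortho/para to the methoxy groups gives 2-heptyl-4,6-dimethoxybenzaldehyde F7.
- Pinnick oxidation (NaClO2, NaH2PO4, 2-methylbut-2-ene, t-BuOH/H2O) gives 18.

**3. Step 2.**
- What may go wrong: chloride may dealkylate the cationic adduct to the β-keto ester stage. A second acylation may occur at the central carbon. The acid-sensitive product may hydrolyse during isolation.
- Fallback: it sets out from 6 and comes back at 7. It builds the same carbon chain with chlorides as placeholders for the methoxy groups.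
- AlCl3-mediated acylation of 1,1-dichloroethene with 6 (CH2Cl2, 0 °C to rt) gives 4,4,4-trichlorobutan-2-one F8.
- F8 loses HCl on distillation to give 4,4-dichlorobut-3-en-2-one F9.
- Two addition–elimination events with NaOMe (2.1 equiv) in MeOH at 0 °C replace both chlorides and give 7.

## Further compounds

F1 | step 4 | 2-heptyl-4,6-dihydroxybenzoic acid | CCCCCCCc1cc(O)cc(O)c1C(=O)O
F2 | step 4 | benzyl 2-heptyl-4,6-dihydroxybenzoate | CCCCCCCc1cc(O)cc(O)c1C(=O)OCc1ccccc1
F3 | step 4 | benzyl 4-(allyloxy)-2-heptyl-6-hydroxybenzoate | CCCCCCCc1cc(OCC=C)cc(O)c1C(=O)OCc1ccccc1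
F4 | step 4 | benzyl 4-(allyloxy)-2-heptyl-6-methoxybenzoate | CCCCCCCc1cc(OCC=C)cc(OC)c1C(=O)OCc1ccccc1
F5 | step 6 | heptylmagnesium bromide | CCCCCCC[Mg]Br
F6 | step 6 | 1-heptyl-3,5-dimethoxybenzene | CCCCCCCc1cc(OC)cc(OC)c1
F7 | step 6 | 2-heptyl-4,6-dimethoxybenzaldehyde | CCCCCCCc1cc(OC)cc(OC)c1C=O
F8 | step 2 | 4,4,4-trichlorobutan-2-one | CC(=O)CC(Cl)(Cl)Cl
F9 | step 2 | 4,4-dichlorobut-3-en-2-one | CC(=O)C=C(Cl)Cl
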